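**Retrosynthetic overview**
- The last step unmasks the 4(1H)-quinolone (N1–H, C4=O) by hydrogenolysis of an O4-benzyl ether; until then the benzyl group holds the hetero ring as a true pyridine ring (4-benzyloxyquinoline).
- Key disconnection: the side-chain bond between the CH2 on ring carbon C2 and the next CH2. The two halves are 4-(benzyloxy)-3-methoxy-2-methylquinoline and unprotected 10-methylundecane-1,10-diol, joined by an Ir-catalysed hydrogen-autotransfer (borrowing-hydrogen) C-alkylation: C(sp3)–H plus C(sp3)–OH, with water as the only coproduct.
- Enabling feature: the CH3 on C2 lies α to the N1=C2 bond of the pyridine ring (2-picolyl-type C–H, anion delocalised onto N1). The distal C(CH3)2OH carbon carries no hydrogen, so only the primary CH2OH can be dehydrogenated.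
- Ring order: the benzene ring comes from aniline; the pyridone ring is built once, before the key step, by Conrad–Limpach synthesis (N1–C2 by enamine condensation, then C4–C4a by thermal cyclisation). The diol comes from methyl 10-hydroxydecanoate and MeMgBr.

Key step: step 5

Remark: the target has no stereocentre and no stereogenic double bond, so no enantiomer has to be selected; it is made as the 4(1H)-quinolone tautomer.

**Step 1**
Reactants: 1 aniline; 2 methyl 2-methoxy-3-oxobutanoate
Product: 3 methyl (E)-2-methoxy-3-(phenylamino)but-2-enoate
Conditions: p-TsOH·H2O (2 mol %), cyclohexane, reflux, Dean–Stark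
Reagents that add atoms: none
Why: Acid-catalysed condensation of the ketone carbonyl of 2 (more electrophilic than the ester) with aniline under water removal should give the β-anilino enoate, the first stage of the Conrad–Limpach synthesis; the N–H···O=C hydrogen bond sets the E geometry and the moderate temperature avoids the anilide (Knorr) channel.

**Step 2**
Reactants: 3 methyl (E)-2-methoxy-3-(phenylamino)but-2-enoate
Product: 4 3-methoxy-2-methylquinolin-4(1H)-one
Conditions: Ph2O, 250 °C (3 added slowly to the hot solvent, MeOH distilled off); cool, hexane, filter
Reagents that add atoms: none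
Why: Conrad–Limpach thermal cyclisation: the enamino ester should lose methanol and close the C4–C4a bond onto an ortho carbon of the aniline ring (both ortho positions are equivalent), then tautomerise to the 4(1H)-quinolone.

**Step 3**
Reactants: 4 3-methoxy-2-methylquinolin-4(1H)-one
Product: 5 4-(benzyloxy)-3-methoxy-2-methylquinoline
Conditions: BnBr (1.2 equiv), Ag2CO3 (1.0 equiv), toluene, 80 °C, dark
Reagents that add atoms: benzyl bromide, BrCc1ccccc1
Why: Silver-assisted alkylation of the ambident quinolone should go to oxygen (charge-controlled, with N1 shielded by the C2 methyl and the peri C8–H), as in the Ag2CO3 O-alkylation of pyridones and quinolones, giving the aromatic 4-alkoxyquinoline.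

**Step 4**
Reactants: 6 methyl 10-hydroxydecanoate
Product: 7 10-methylundecane-1,10-diol
Conditions: MeMgBr (3.5 equiv), THF, 0 °C to rt; then H2O/aq NH4Cl
Reagents that add atoms: methylmagnesium bromide, C[Mg]Br
Why: Grignard addition to an ester: the first equivalent deprotonates the primary hydroxyl and two more add through the methyl ketone to give the tertiary carbinol.

**Step 5**
Reactants: 5 4-(benzyloxy)-3-methoxy-2-methylquinoline; 7 10-methylundecane-1,10-diol
Product: 10 12-[4-(benzyloxy)-3-methoxyquinolin-2-yl]-2-methyldodecan-2-ol, via 10-hydroxy-10-methylundecanal 8 (not isolated), via (E)-2-alkenylquinoline 9 (not isolated)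
Conditions: [Ir(cod)Cl]2 (2.5 mol %), PPh3 (10 mol %), KOt-Bu (0.5 equiv), 7 (1.3 equiv), 1,4-dioxane, 130 °C, sealed tube, Ar
Reagents that add atoms: none
Why: The iridium alkoxide of the primary CH2OH of 7 should undergo β-hydride elimination to aldehyde 8 and an Ir hydride, while KOt-Bu reversibly deprotonates the C2 methyl of 5 to an anion delocalised onto N1 that adds to 8 and dehydrates (E1cB) to the (E)-alkene 9. The Ir hydride then returns the borrowed hydrogen by conjugate reduction of the C=C bond polarised by C2=N1, giving 10 with water as the only coproduct. The closest known reaction type is the Ir-catalysed hydrogen-autotransfer C-alkylation of 2-methylquinolines and other methyl N-heteroarenes with primary alcohols, aliphatic ones included. No ring is closed and no stereocentre is formed, since the E-alkene 9 is transient and is saturated. The step needs chemoselectivity between the two hydroxyls, which the substrate secures because the tertiary carbinol carbon has no hydrogen and cannot be dehydrogenated, so the diol runs unprotected. It also needs site- and mono-selectivity, secured because the C2 methyl is the only azaallylic C–H once the O4-benzyl group fixes the pyridine tautomer, and because the new C2–CH2 group in 10 is less acidic and is flanked by the 3-methoxy group.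

**Step 6**
Reactants: 10 12-[4-(benzyloxy)-3-methoxyquinolin-2-yl]-2-methyldodecan-2-ol
Product: 11 2-(11-hydroxy-11-methyldodecyl)-3-methoxyquinolin-4(1H)-one
Conditions: H2 (1 atm), 10 % Pd/C, EtOH, rt
Reagents that add atoms: none
Why: Catalytic hydrogenolysis of the benzylic C–O bond should release the 4-hydroxyquinoline, which tautomerises to the 4(1H)-quinolone; the methyl ether, the tertiary alcohol and the rings are inert at 1 atm, and any alkene 9 carried over from step 5 would be saturated in the same operation.

**Compound list**
1 | aniline | Nc1ccccc1 | starting material
2 | methyl 2-methoxy-3-oxobutanoate | COC(=O)C(OC)C(C)=O | starting material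
3 | methyl (E)-2-methoxy-3-(phenylamino)but-2-enoate | COC(=O)/C(OC)=C(/C)Nc1ccccc1 | intermediate
4 | 3-methoxy-2-methylquinolin-4(1H)-one | COc1c(C)[nH]c2ccccc2c1=O | intermediate
5 | 4-(benzyloxy)-3-methoxy-2-methylquinoline | COc1c(C)nc2ccccc2c1OCc1ccccc1 | intermediate
6 | methyl 10-hydroxydecanoate | COC(=O)CCCCCCCCCO | starting material
7 | 10-methylundecane-1,10-diol | OCCCCCCCCCC(C)(C)O | intermediate
8 | 10-hydroxy-10-methylundecanal (formed in the flask in step 5) | O=CCCCCCCCCC(C)(C)O | intermediate
9 | (E)-12-[4-(benzyloxy)-3-methoxyquinolin-2-yl]-2-methyldodec-11-en-2-ol (formed in the flask in step 5) | COc1c(/C=C/CCCCCCCCC(C)(C)O)nc2ccccc2c1OCc1ccccc1 | intermediate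
10 | 12-[4-(benzyloxy)-3-methoxyquinolin-2-yl]-2-methyldodecan-2-ol | COc1c(CCCCCCCCCCC(C)(C)O)nc2ccccc2c1OCc1ccccc1 | intermediate
11 | 2-(11-hydroxy-11-methyldodecyl)-3-methoxyquinolin-4(1H)-one | COc1c(CCCCCCCCCCC(C)(C)O)[nH]c2ccccc2c1=O | target

**Step count**
Total steps: 6. Longest linear sequence: 5 (steps 1, 2, 3, 5, 6); step 4 makes the second fragment.

**Steps most likely to fail**

Step 5. The quinoline carries two donor oxygens and is a weaker C–H acid than 2-methylquinoline. Condensation may therefore lag behind dehydrogenation, so the aliphatic aldehyde self-condenses (aldol/Guerbet) or is esterified (Tishchenko type). The primary alkoxide may also exchange with the benzyloxy group at C4 at 130 °C. Incomplete return of hydrogen is harmless, because step 6 saturates the alkene. The fallback replaces hydrogen autotransfer by stoichiometric lateral metalation; it sets out from 5 (with 7 as the chain source) and comes back at 10. Diol 7 is converted at its primary hydroxyl only (I2, PPh3, imidazole, CH2Cl2, 0 °C; Appel reaction) into 11-iodo-2-methylundecan-2-ol F1. Compound 5 (2.2 equiv) is deprotonated at the C2 methyl with LDA (THF, −78 °C) and the 2-lithiomethyl anion is alkylated with F1. One equivalent of the anion is consumed by the tertiary hydroxyl and returns as 5; NH4Cl work-up should give 10, which goes on to step 6.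

Step 3. The ambident quinolone may be benzylated at N1 in competition with O4, and the N-benzyl quinolone cannot serve in the key step. The fallback fixes the site by substitution at carbon; it sets out from 4 and comes back at 5. Compound 4 is heated with POCl3 (toluene, 100 °C) to give 4-chloro-3-methoxy-2-methylquinoline F2, and nucleophilic aromatic substitution with sodium benzyloxide (BnOH, NaH, DMF, 80 °C) should give 5.

Step 2. At 250 °C the enamino ester may equilibrate towards the anilide and cyclise in the Knorr sense, or decompose with loss of the methoxy methyl, eroding the ring closure. The fallback closes the ring by a Camps cyclisation; it sets out from 1 and comes back at 4. Aniline 1 is ortho-acylated with methoxyacetonitrile (BCl3, AlCl3, 1,2-dichloroethane, reflux; Sugasawa reaction) to the ketimine 1-(2-aminophenyl)-2-methoxyethan-1-imine F3, which is hydrolysed in the aqueous HCl work-up to 1-(2-aminophenyl)-2-methoxyethan-1-one F4. N-Acetylation (Ac2O, pyridine, rt) gives N-[2-(2-methoxyacetyl)phenyl]acetamide F5. NaOH in dioxane at 110 °C should then deprotonate the more acidic methoxy-bearing ketone α-carbon, which attacks the amide carbonyl and dehydrates to 4.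

**Further compounds**
F1 | step 5 | 11-iodo-2-methylundecan-2-ol | CC(C)(O)CCCCCCCCCI
F2 | step 3 | 4-chloro-3-methoxy-2-methylquinoline | COc1c(C)nc2ccccc2c1Cl
F3 | step 2 | 1-(2-aminophenyl)-2-methoxyethan-1-imine | COCC(=N)c1ccccc1N
F4 | step 2 | 1-(2-aminophenyl)-2-methoxyethan-1-one | COCC(=O)c1ccccc1N
F5 | step 2 | N-[2-(2-methoxyacetyl)phenyl]acetamide | COCC(=O)c1ccccc1NC(C)=O
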